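## Retrosynthetic overview

1. The target has two CH(iPr) stereocenters, each joining the central acylphloroglucinol to a syncarpic acid unit. I disconnect both CH–syncarpyl bonds by reversing the usual Knoevenagel/Friedel–Crafts polarity. The arene becomes a bis(ortho-quinone methide) electrophile and syncarpic acid is the nucleophile, and one catalytic, doubly asymmetric 1,4-addition sets both stereocenters.
2. The bis-o-QM is masked as a bench-stable bis(α-tosylalkyl)acylphloroglucinol. That sulfone comes from hexanoylphloroglucinol, isobutyraldehyde and sodium p-toluenesulfinate.
3. Hexanoylphloroglucinol comes from phloroglucinol by C-acylation with hexanoic acid. Syncarpic acid comes from phloroglucinol by dearomative tetra-C-methylation, so the trione ring is made first and the aromatic core is kept. Only the central arene and the two trione rings are present, so no further rings are formed.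
4. Assumption: the acyl group CCCCCC(=O) is hexanoyl. CIP analysis of the target SMILES gives (R,R) at both methine carbons, with priorities syncarpyl > aryl > iPr > H. The catalyst pseudoenantiomer that delivers (R,R) is assigned by a test reaction.

## Route

**Step 1**
Reactants: 1 phloroglucinol; 2 hexanoic acid
Product: 3, 2',4',6'-trihydroxyhexanophenone (1-(2,4,6-trihydroxyphenyl)hexan-1-one)
Conditions: BF3·OEt2, 85 °C, 2 h; aqueous workup
Reagents that add atoms: none beyond reactant 2 (BF3 is not incorporated)
Why: BF3-mediated Friedel–Crafts C-acylation of phloroglucinol; the three ring positions are equivalent, and the product is deactivated by the acyl group and its intramolecular H-bonds, so mono-acylation dominates. No stereocenter is formed.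

**Step 2**
Reactants: 1 phloroglucinol; 4 iodomethane
Product: 5, syncarpic acid (2,2,4,4-tetramethylcyclohexane-1,3,5-trione)
Conditions: NaOMe (6 equiv), MeI (5 equiv), MeOH, reflux, 4 h; then acidify and extract into aqueous NaHCO3 to separate it from the neutral hexamethyl byproduct
Reagents that add atoms: iodomethane, CI
Why: Dearomative exhaustive C-methylation of the phloroglucinolate through its trione tautomer, a known classical preparation. The strongly acidic tetramethyl product (pKa about 4) is separated from the over-methylated neutral byproduct by base extraction.

**Step 3**
Reactants: 3 2',4',6'-trihydroxyhexanophenone; 6 isobutyraldehyde; 7 sodium p-toluenesulfinate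
Product: 8, 1-{2,4,6-trihydroxy-3,5-bis[2-methyl-1-(4-methylphenylsulfonyl)propyl]phenyl}hexan-1-one (mixture of sulfone epimers)
Conditions: 6 (3 equiv), 7 (3.5 equiv), HCO2H (10 equiv), H2O/MeCN 1:1, 40 °C, 24 h; the product is collected by filtration and used without chromatography
Reagents that add atoms: sodium p-toluenesulfinate, Cc1ccc(cc1)S(=O)[O-].[Na+]
Why: Proposed new method: acid-promoted aldehyde–phenol condensation gives the o-QM, which sulfinic acid traps reversibly at sulfur; the sulfone is the thermodynamic sink and precipitates. The closest known reaction is the three-component synthesis of 2-(α-tosylalkyl)phenols (o-QM precursors) from phenols, aldehydes and sulfinic acid, here applied twice to an acylphloroglucinol (each condensation is ArH + RCHO + TsH − H2O). The sulfone stereocenters are labile and are destroyed when the planar o-QM forms in Step 4, so they need no control.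

**Step 4 (key step)**
Reactants: 8 bis-sulfone; 5 syncarpic acid (2.6 equiv); 9 catalyst (quinidine- or quinine-derived 9-epi-amino squaramide, 20 mol %; the pseudoenantiomer that gives (R,R)-10)
Product: 10, myrtucommulone F
Conditions: 9 (20 mol %), K2CO3 (5 equiv), CH2Cl2, 0 °C, 72 h; cold dilute HCl to pH 3; chromatography on silica with 1% AcOH to remove the meso (R,S) diastereomer; recrystallization
Reagents that add atoms: none (the syncarpic acid is a listed reactant; p-toluenesulfinate is lost)
Why: Proposed new method: base deprotonates a phenol and expels sulfinate to give an H-bonded o-QM, and the syncarpic acid enolate (ion-paired to the protonated quinuclidinium, with the o-QM oxygen bound by the squaramide NH groups) adds to the exocyclic carbon face-selectively. The second arm repeats this independently because the two centers are remote. The closest known reaction is the cinchona-squaramide-catalyzed asymmetric conjugate addition of 1,3-dicarbonyls to in situ o-QMs from 2-(α-tosylalkyl)phenols. Each center is set by catalyst control. If each arm has er ≈ 93:7, the (R,R):(R,S, meso):(S,S) ratio is ≈ 86:13:0.5. The meso diastereomer is removed by achiral chromatography, which leaves (R,R) at ≈ 99% ee (Horeau-type amplification). The product is not heated or exposed to strong acid or base afterward, so retro-Michael racemization is avoided.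

## Compound list

| # | Name | SMILES | Role |
|---|---|---|---|
| 1 | Phloroglucinol | Oc1cc(O)cc(O)c1 | starting material |
| 2 | Hexanoic acid | CCCCCC(=O)O | starting material |
| 3 | 2',4',6'-Trihydroxyhexanophenone | CCCCCC(=O)c1c(O)cc(O)cc1O | intermediate |
| 4 | Iodomethane | CI | starting material |
| 5 | Syncarpic acid | CC1(C)C(=O)CC(=O)C(C)(C)C1=O | intermediate |
| 6 | Isobutyraldehyde | CC(C)C=O | starting material |
| 7 | Sodium p-toluenesulfinate | Cc1ccc(cc1)S(=O)[O-].[Na+] | starting material |
| 8 | Bis(α-tosylalkyl)acylphloroglucinol (sulfone epimers, unassigned) | CCCCCC(=O)c1c(O)c(C(C(C)C)S(=O)(=O)c2ccc(C)cc2)c(O)c(C(C(C)C)S(=O)(=O)c2ccc(C)cc2)c1O | intermediate |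
| 9 | Quinidine- or quinine-derived 9-epi-amino squaramide organocatalyst (N'-3,5-bis(trifluoromethyl)phenyl), commercially available; configuration not encoded in the SMILES | COc1ccc2nccc(C(NC5=C(Nc6cc(C(F)(F)F)cc(C(F)(F)F)c6)C(=O)C5=O)C3CC4CCN3CC4C=C)c2c1 | starting material |
| 10 | Myrtucommulone F, (R,R) | CCCCCC(=O)c1c(O)c([C@H](C2=C(O)C(C)(C)C(=O)C(C)(C)C2=O)C(C)C)c(O)c([C@H](C2=C(O)C(C)(C)C(=O)C(C)(C)C2=O)C(C)C)c1O | target |

## Summary

Total steps: 4 (Step 2 is a parallel branch).
Longest linear sequence: 3 steps (1 → 3 → 8 → 10, i.e. Steps 1, 3 and 4).

## Three steps most likely to fail

1. **Step 4 (enantioselectivity).** The uncatalyzed background addition to the o-QM is fast, and an alkyl (iPr) o-QM is a poorer substrate for these catalysts than aryl ones. Fallback: use the racemic three-component Knoevenagel–Michael assembly of 3, 6 and 5, then obtain (R,R) by preparative chiral-phase HPLC or by diastereomeric-salt crystallization with a chiral amine, since the acidic product is configurationally stable at room temperature.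
2. **Step 3 (bis-sulfone formation).** Diarylmethane oligomers from o-QM capture by a second arene, or stopping at the mono-sulfone, are possible. Fallback: skip the sulfone and generate the o-QMs directly from 3 and 6 in the presence of 5, using a chiral phosphoric acid as organocatalyst in a one-pot three-component coupling.
3. **Step 2 (syncarpic acid yield).** Mixtures of tetra- and hexa-methylated products limit the yield. Fallback: tetra-C-methylate 2,4,6-trihydroxyacetophenone (MeI/NaOMe) to the 6-acetylsyncarpic acid, then deacetylate by base-mediated retro-Claisen cleavage.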